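**Plan**
- Cuts, in retrosynthetic order: C12–C13 (sp3–sp2 coupling of a C9-vinyl decalin with a four-carbon vinyl iodide), then C7–C8 and C9–C10 together, then C4–C5 with C3–Br (bromonium cyclisation of an acyclic geranate).
- Enabling feature: in ring B (C5–C10) the carbinol C8 (CH3, OH) sits between the chain-bearing C9 and C7, and C9 is bonded to the quaternary C10. Reading C8(OH)CH3 as a hydrated exocyclic C8=C17 alkene and C5–H as a reduced C5=C6 alkene turns ring B into a 4-methylidenecyclohexene with an acyl group on C9. That is the [4+2] retron of the diene C7=C6–C5=C10 (C5=C10 lies in ring A) and an allenic acyl unit C17=C8=C9–C11=O, whose linear sp-carbon C8 lets the hindered C10 and the future carbinol carbon be joined in one event.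
- Forward order: ring A first (bromocyclisation, then conversion to the 2-vinylcyclohexene), ring B by the cycloaddition, then C9 inversion, C8 hydration and C5 reduction on the helper alkenes, and last the side chain by hydroboration/Suzuki coupling. Helpers removed: oxazolidinone (step 8), thioester (step 13), silyl ether (step 17).
- Stereochemistry: C10 from the (R)-oxazolidinone-controlled face of the dienophile in the endo mode; C9 by kinetic protonation; C8–OH and C5–H by radical capture on the face opposite the C10 methyl. C3–Br is formed as a racemate in the bromocyclisation and is resolved by the chiral dienophile at the cycloaddition. The (E)-alkene comes from syn-hydrozirconation and stereoretentive coupling.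

Key step: step 7

Remark: positions are given with terpenoid locants (C1–C10 ring carbons, C11–C15 chain, C17 = methyl carbon on C8, C20 = methyl on C10).
Remark: the monocyclic ring-A intermediates are racemic at the bromine-bearing carbon; their SMILES show the enantiomer that is carried into the target, and the enantiomers are parted at the cycloaddition.

Step 1
Reactants: 1 methyl (2E)-3,7-dimethylocta-2,6-dienoate (methyl geranate)
Product: 2 methyl rac-(1S,5R)-5-bromo-2,6,6-trimethylcyclohex-2-ene-1-carboxylate (major double-bond isomer; the exocyclic and the conjugated isomers are carried along)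
Conditions: Et2SBr·SbCl5Br (1.1 equiv), MeNO2, −25 °C; aq. NaHCO3/Na2S2O3
Reagents that add atoms: bromodiethylsulfonium bromopentachloroantimonate, CC[S+](Br)CC.Cl[Sb-](Cl)(Cl)(Cl)(Cl)Br
Why: Bromonium-induced cation–olefin cyclisation, in which Br+ goes only to the electron-rich 6,7-alkene and the α-carbon of the enoate closes the six-membered ring through a chair-like transition state that puts bromine equatorial (the C3 centre, formed as a racemate), the tertiary cation then losing a proton.

Step 2
Reactants: 2 methyl rac-(1S,5R)-5-bromo-2,6,6-trimethylcyclohex-2-ene-1-carboxylate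
Product: 3 rac-[(1S,5R)-5-bromo-2,6,6-trimethylcyclohex-2-en-1-yl]methanol (with its double-bond isomers)
Conditions: i-Bu2AlH (2.5 equiv), CH2Cl2, −78 → 0 °C; aq. potassium sodium tartrate
Reagents that add atoms: none
Why: Hydride reduction of the ester to the primary alcohol, which leaves the hindered secondary alkyl bromide untouched and changes no stereocentre.

Step 3
Reactants: 3 rac-[(1S,5R)-5-bromo-2,6,6-trimethylcyclohex-2-en-1-yl]methanol
Product: 5 racemic 5-bromo-2,6,6-trimethylcyclohex-1-ene-1-carbaldehyde, via unconjugated aldehyde 4 (not isolated)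
Conditions: DMP, NaHCO3, CH2Cl2, 0 °C → rt; then KOH (0.2 equiv), MeOH, rt
Reagents that add atoms: none
Why: Periodinane oxidation followed by base-mediated isomerisation through the dienolate moves every double-bond isomer into conjugation (the β-cyclocitral pattern), which erases the C5 centre so that only the bromine-bearing centre remains.

Step 4
Reactants: 5 racemic 5-bromo-2,6,6-trimethylcyclohex-1-ene-1-carbaldehyde
Product: 6 racemic 4-bromo-2-ethenyl-1,3,3-trimethylcyclohex-1-ene
Conditions: Ph3PCH3Br, KOtBu, THF, 0 °C → rt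
Reagents that add atoms: methyltriphenylphosphonium bromide, C[P+](c1ccccc1)(c1ccccc1)c1ccccc1.[Br-]
Why: Wittig methylenation of the hindered enal gives the 2-vinylcyclohexene (C7=C6–C5=C10) without creating a stereocentre.

Step 5
Reactants: 7 ethyl buta-2,3-dienoate
Product: 8 buta-2,3-dienoic acid
Conditions: LiOH, THF/H2O, 0 °C; then 1 M HCl
Reagents that add atoms: lithium hydroxide, [Li+].[OH-]
Why: Ester saponification, run cold to limit conjugate addition of hydroxide to the allene, frees the acid.

Step 6
Reactants: 8 buta-2,3-dienoic acid; 9 (4R)-4-benzyl-1,3-oxazolidin-2-one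
Product: 11 (4R)-4-benzyl-3-(buta-2,3-dienoyl)-1,3-oxazolidin-2-one, via mixed pivalic anhydride 10 (not isolated)
Conditions: PivCl, Et3N, THF, −20 °C; then 9, LiCl, −20 °C → rt
Reagents that add atoms: none
Why: N-Acylation of the oxazolidinone through the mixed anhydride installs the chiral controller on the allenic acyl unit without creating a stereocentre.

Step 7
Reactants: 6 racemic 4-bromo-2-ethenyl-1,3,3-trimethylcyclohex-1-ene (2.5 equiv); 11 (4R)-4-benzyl-3-(buta-2,3-dienoyl)-1,3-oxazolidin-2-one
Product: 12 (4R)-4-benzyl-3-{[(1S,6R,8aS)-6-bromo-5,5,8a-trimethyl-2-methylidene-1,2,3,5,6,7,8,8a-octahydronaphthalen-1-yl]carbonyl}-1,3-oxazolidin-2-one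
Conditions: Et2AlCl (1.4 equiv based on 11), CH2Cl2, −78 → −30 °C
Reagents that add atoms: none
Why: Lewis-acid-promoted Diels–Alder reaction: Et2AlCl chelates the two imide carbonyls (s-cis acyl) and lowers the LUMO of the α,β-bond of the allene, and the diene adds in a concerted but asynchronous [4+2] step in which the unhindered CH2 terminus C7 bonds first to the electrophilic sp-carbon C8 and C9 then closes onto C10. The closest known reactions are the aluminium-chelate cycloadditions of N-enoyl oxazolidinones and the cycloadditions of chiral allenic esters that give methylidenecyclohexenes. Ring B is closed by the intermolecular suprafacial union of C7=C6–C5=C10 with C8=C9, which leaves the C5=C6 alkene and the exocyclic C8=C17 alkene as handles. The quaternary centre C10 is set by the auxiliary, whose benzyl group blocks one face of the chelated dienophile so that the diene meets the Cα-re face in the endo mode and the C10 methyl ends on the face away from the new C9–C10 bond; C9 is set by the endo rule (acyl trans to the C10 methyl) and is corrected in step 9. The step needs regioselectivity (secured by the polarised acyl allene and by the steric difference between the CH2 and the fully substituted diene termini), [4+2] over [2+2] periselectivity (favoured because the developing allyl-cation character at C10 collapses to the six-membered ring), and endo and facial selectivity (secured by the chelate and by the half-chair of ring A, which shows only axial hydrogens to the dienophile when bromine is equatorial). Because this matched geometry exists only for the (R)-diene, the reagent should take that enantiomer preferentially from the racemate, and any adduct of the (S)-diene is a diastereomer that chromatography removes.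

Step 8
Reactants: 12 the cycloadduct imide
Product: 13 S-ethyl (1S,6R,8aS)-6-bromo-5,5,8a-trimethyl-2-methylidene-1,2,3,5,6,7,8,8a-octahydronaphthalene-1-carbothioate
Conditions: EtSH, n-BuLi, THF, −78 → 0 °C; aq. NH4Cl
Reagents that add atoms: ethanethiol, CCS
Why: Thiolate acyl transfer cleaves the exocyclic imide carbonyl, returns the auxiliary, and gives a thioester that can be enolised and later reduced to the aldehyde, with no stereocentre touched.

Step 9
Reactants: 13 the C9-epimeric thioester
Product: 15 S-ethyl (1R,6R,8aS)-6-bromo-5,5,8a-trimethyl-2-methylidene-1,2,3,5,6,7,8,8a-octahydronaphthalene-1-carbothioate, via lithium dienolate 14 (not isolated)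
Conditions: LiN(SiMe3)2 (1.2 equiv), THF, −78 °C; then AcOH, −78 °C
Reagents that add atoms: none
Why: Deconjugative kinetic protonation, in which the cross-conjugated dienolate takes its proton at the α-carbon C9 on the face opposite the C10 methyl, so that C9 is inverted (acyl now cis to the C10 methyl, as in the target) and the exocyclic alkene is kept.

Step 10
Reactants: 15 the thioester with the target configuration at C9
Product: 17 S-ethyl (1S,2S,6R,8aS)-6-bromo-2-hydroxy-2,5,5,8a-tetramethyl-1,2,3,5,6,7,8,8a-octahydronaphthalene-1-carbothioate, via tertiary hydroperoxide 16 (not isolated)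
Conditions: Mn(dpm)3 (10 mol%), PhSiH3, O2 (1 atm), i-PrOH/CH2Cl2, 0 °C; then PPh3
Reagents that add atoms: dioxygen, O=O
Why: Mukaiyama-type hydration by metal-hydride hydrogen-atom transfer, in which H• adds to the terminal carbon C17 of the 1,1-disubstituted alkene in preference to the hindered C5=C6 alkene and the tertiary C8 radical captures O2 on the face opposite the C10 methyl, giving the carbinol with its methyl cis to the C10 methyl.

Step 11
Reactants: 17 the unsaturated hydroxy thioester
Product: 18 S-ethyl (1S,2S,4aS,6R,8aR)-6-bromo-2-hydroxy-2,5,5,8a-tetramethyldecahydronaphthalene-1-carbothioate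
Conditions: Mn(dpm)3 (20 mol%), PhSiH3, t-BuOOH, i-PrOH, rt, argon
Reagents that add atoms: none
Why: Radical hydrogenation by hydrogen-atom transfer, in which H• adds to C6 and the tertiary C5 radical takes its hydrogen on the face opposite the axial methyls on C10 and C4, giving the trans-decalin while the C–Br bond and the thioester are left alone.

Step 12
Reactants: 18 the trans-decalin hydroxy thioester
Product: 19 S-ethyl (1S,2S,4aS,6R,8aR)-6-bromo-2,5,5,8a-tetramethyl-2-[(triethylsilyl)oxy]decahydronaphthalene-1-carbothioate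
Conditions: Et3SiOTf, 2,6-lutidine, CH2Cl2, −78 → 0 °C
Reagents that add atoms: triethylsilyl trifluoromethanesulfonate, CC[Si](CC)(CC)OS(=O)(=O)C(F)(F)F
Why: Silylation of the tertiary alcohol with the silyl triflate blocks retro-aldol cleavage and β-elimination in the next two steps.

Step 13
Reactants: 19 the silyl-protected thioester
Product: 20 (1S,2S,4aS,6R,8aR)-6-bromo-2,5,5,8a-tetramethyl-2-[(triethylsilyl)oxy]decahydronaphthalene-1-carbaldehyde
Conditions: i-Bu2AlH (1.2 equiv), CH2Cl2, −78 °C; aq. potassium sodium tartrate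
Reagents that add atoms: none
Why: Partial hydride reduction of the thioester stops at the aldehyde at low temperature and does not enolise C9.

Step 14
Reactants: 20 the C11 aldehyde
Product: 21 {[(1S,2S,4aS,6R,8aR)-6-bromo-1-ethenyl-2,5,5,8a-tetramethyldecahydronaphthalen-2-yl]oxy}triethylsilane
Conditions: Ph3PCH3Br, KN(SiMe3)2, THF, −78 → 0 °C
Reagents that add atoms: methyltriphenylphosphonium bromide, C[P+](c1ccccc1)(c1ccccc1)c1ccccc1.[Br-]
Why: Wittig methylenation with the small non-stabilised ylide converts the hindered aldehyde into the C11=C12 vinyl group faster than it can epimerise C9.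

Step 15
Reactants: 22 but-2-yn-1-ol
Product: 24 (2E)-3-iodobut-2-en-1-ol, via alkenylzirconocene 23 (not isolated)
Conditions: Cp2Zr(H)Cl (2.5 equiv), THF, rt; then I2, 0 °C
Reagents that add atoms: iodine, II
Why: Hydrozirconation–iodination, in which syn addition places zirconium on the methyl-bearing carbon (the less hindered position) and iodinolysis with retention gives the (E)-vinyl iodide.

Step 16
Reactants: 21 the C9-vinyl decalin; 24 (2E)-3-iodobut-2-en-1-ol
Product: 26 (2E)-5-{(1S,2S,4aS,6R,8aR)-6-bromo-2,5,5,8a-tetramethyl-2-[(triethylsilyl)oxy]decahydronaphthalen-1-yl}-3-methylpent-2-en-1-ol, via B-alkyl-9-BBN 25 (not isolated)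
Conditions: 9-BBN (1.5 equiv), THF, rt → 50 °C; then 24, Pd(dppf)Cl2 (5 mol%), AsPh3, Cs2CO3, DMF/H2O, rt
Reagents that add atoms: none
Why: B-alkyl Suzuki–Miyaura coupling, in which 9-BBN adds only to the terminal carbon of the vinyl group and the sp3–sp2 coupling keeps the (E)-geometry of the iodide, the secondary alkyl bromide being inert to the palladium catalyst.

Step 17
Reactants: 26 the silyl ether of the target
Product: 27 (1S,2S,4aS,6R,8aR)-6-bromo-1-[(3E)-5-hydroxy-3-methylpent-3-en-1-yl]-2,5,5,8a-tetramethyldecahydronaphthalen-2-ol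
Conditions: Bu4NF, THF, 0 °C → rt
Reagents that add atoms: none
Why: Fluoride-mediated desilylation frees the tertiary alcohol and gives the target, the equatorial bromide having no anti-periplanar hydrogen for elimination.

**Compound list**
1 | methyl (2E)-3,7-dimethylocta-2,6-dienoate (methyl geranate) | CC(C)=CCC/C(C)=C/C(=O)OC | starting material
2 | methyl (1S,5R)-5-bromo-2,6,6-trimethylcyclohex-2-ene-1-carboxylate, racemic, with its exocyclic and conjugated double-bond isomers | CC1=CC[C@@H](Br)C(C)(C)[C@H]1C(=O)OC | intermediate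
3 | [(1S,5R)-5-bromo-2,6,6-trimethylcyclohex-2-en-1-yl]methanol, racemic, with its double-bond isomers | CC1=CC[C@@H](Br)C(C)(C)[C@H]1CO | intermediate
4 | (1S,5R)-5-bromo-2,6,6-trimethylcyclohex-2-ene-1-carbaldehyde, racemic, with its double-bond isomers (not isolated) | CC1=CC[C@@H](Br)C(C)(C)[C@H]1C=O | intermediate
5 | 5-bromo-2,6,6-trimethylcyclohex-1-ene-1-carbaldehyde, racemic (5R shown) | CC1=C(C=O)C(C)(C)[C@H](Br)CC1 | intermediate
6 | 4-bromo-2-ethenyl-1,3,3-trimethylcyclohex-1-ene, racemic (4R shown) | CC1=C(C=C)C(C)(C)[C@H](Br)CC1 | intermediate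
7 | ethyl buta-2,3-dienoate | C=C=CC(=O)OCC | starting material
8 | buta-2,3-dienoic acid | C=C=CC(=O)O | intermediate
9 | (4R)-4-benzyl-1,3-oxazolidin-2-one | O=C1N[C@H](Cc2ccccc2)CO1 | starting material
10 | buta-2,3-dienoic pivalic anhydride (not isolated) | C=C=CC(=O)OC(=O)C(C)(C)C | intermediate
11 | (4R)-4-benzyl-3-(buta-2,3-dienoyl)-1,3-oxazolidin-2-one | C=C=CC(=O)N1[C@H](Cc2ccccc2)COC1=O | intermediate
12 | (4R)-4-benzyl-3-{[(1S,6R,8aS)-6-bromo-5,5,8a-trimethyl-2-methylidene-1,2,3,5,6,7,8,8a-octahydronaphthalen-1-yl]carbonyl}-1,3-oxazolidin-2-one (acyl trans to the C10 methyl) | O=C(N1C(=O)OC[C@H]1Cc1ccccc1)[C@@H]1[C@]2(C)CC[C@@H](Br)C(C)(C)C2=CCC1=C | intermediate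
13 | S-ethyl (1S,6R,8aS)-6-bromo-5,5,8a-trimethyl-2-methylidene-1,2,3,5,6,7,8,8a-octahydronaphthalene-1-carbothioate | CCSC(=O)[C@@H]1[C@]2(C)CC[C@@H](Br)C(C)(C)C2=CCC1=C | intermediate
14 | lithium dienolate of 13 (not isolated) | CCSC([O-])=C1[C@]2(C)CC[C@@H](Br)C(C)(C)C2=CCC1=C.[Li+] | intermediate
15 | S-ethyl (1R,6R,8aS)-6-bromo-5,5,8a-trimethyl-2-methylidene-1,2,3,5,6,7,8,8a-octahydronaphthalene-1-carbothioate (acyl cis to the C10 methyl) | CCSC(=O)[C@H]1[C@]2(C)CC[C@@H](Br)C(C)(C)C2=CCC1=C | intermediate
16 | S-ethyl (1S,2S,6R,8aS)-6-bromo-2-hydroperoxy-2,5,5,8a-tetramethyl-1,2,3,5,6,7,8,8a-octahydronaphthalene-1-carbothioate (not isolated) | CCSC(=O)[C@H]1[C@]2(C)CC[C@@H](Br)C(C)(C)C2=CC[C@]1(C)OO | intermediate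
17 | S-ethyl (1S,2S,6R,8aS)-6-bromo-2-hydroxy-2,5,5,8a-tetramethyl-1,2,3,5,6,7,8,8a-octahydronaphthalene-1-carbothioate | CCSC(=O)[C@H]1[C@]2(C)CC[C@@H](Br)C(C)(C)C2=CC[C@]1(C)O | intermediate
18 | S-ethyl (1S,2S,4aS,6R,8aR)-6-bromo-2-hydroxy-2,5,5,8a-tetramethyldecahydronaphthalene-1-carbothioate | CCSC(=O)[C@H]1[C@]2(C)CC[C@@H](Br)C(C)(C)[C@H]2CC[C@]1(C)O | intermediate
19 | S-ethyl (1S,2S,4aS,6R,8aR)-6-bromo-2,5,5,8a-tetramethyl-2-[(triethylsilyl)oxy]decahydronaphthalene-1-carbothioate | CCSC(=O)[C@H]1[C@]2(C)CC[C@@H](Br)C(C)(C)[C@H]2CC[C@]1(C)O[Si](CC)(CC)CC | intermediate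
20 | (1S,2S,4aS,6R,8aR)-6-bromo-2,5,5,8a-tetramethyl-2-[(triethylsilyl)oxy]decahydronaphthalene-1-carbaldehyde | O=C[C@H]1[C@]2(C)CC[C@@H](Br)C(C)(C)[C@H]2CC[C@]1(C)O[Si](CC)(CC)CC | intermediate
21 | {[(1S,2S,4aS,6R,8aR)-6-bromo-1-ethenyl-2,5,5,8a-tetramethyldecahydronaphthalen-2-yl]oxy}triethylsilane | C=C[C@H]1[C@]2(C)CC[C@@H](Br)C(C)(C)[C@H]2CC[C@]1(C)O[Si](CC)(CC)CC | intermediate
22 | but-2-yn-1-ol | CC#CCO | starting material
23 | (E)-alkenylzirconocene chloride of but-2-yn-1-ol, as its zirconium alkoxide (not isolated) | C/C(=C\CO[Zr](Cl)(C1C=CC=C1)C1C=CC=C1)[Zr](Cl)(C1C=CC=C1)C1C=CC=C1 | intermediate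
24 | (2E)-3-iodobut-2-en-1-ol | C/C(I)=C\CO | intermediate
25 | B-alkyl-9-borabicyclo[3.3.1]nonane from 21, boron on C12 (not isolated) | C(C[C@H]1[C@]2(C)CC[C@@H](Br)C(C)(C)[C@H]2CC[C@]1(C)O[Si](CC)(CC)CC)B1C2CCCC1CCC2 | intermediate
26 | (2E)-5-{(1S,2S,4aS,6R,8aR)-6-bromo-2,5,5,8a-tetramethyl-2-[(triethylsilyl)oxy]decahydronaphthalen-1-yl}-3-methylpent-2-en-1-ol | C/C(=C\CO)CC[C@H]1[C@]2(C)CC[C@@H](Br)C(C)(C)[C@H]2CC[C@]1(C)O[Si](CC)(CC)CC | intermediate
27 | (1S,2S,4aS,6R,8aR)-6-bromo-1-[(3E)-5-hydroxy-3-methylpent-3-en-1-yl]-2,5,5,8a-tetramethyldecahydronaphthalen-2-ol | C/C(=C\CO)CC[C@H]1[C@]2(C)CC[C@@H](Br)C(C)(C)[C@H]2CC[C@]1(C)O | target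

**Step count**
Total: 17 steps. Longest linear sequence: 14 steps (1–4, 7–14, 16, 17).

**Steps most likely to fail**

Step 7. The hindered diene may react too slowly at the temperature needed for chelate control. The Lewis-acid-bound allene may instead add stepwise ([2+2] closure at C6) or trigger cationic oligomerisation of the diene. Leakage from the endo to the exo mode would also invert the facial outcome at C10.
Fallback, from 6 and 8, back at 15: acid 8 is esterified with EtSH (DCC, DMAP, CH2Cl2, 0 °C) to S-ethyl buta-2,3-dienethioate F1. F1 is heated with racemic 6 in toluene at 110 °C without Lewis acid (thermal [4+2] of an allenic ester) to give the racemic thioester cycloadduct F2 as C9 epimers; the diastereomers with bromine trans to the C10 methyl are removed by chromatography. Treatment as in step 9 passes through the racemic lithium dienolate F3 to the racemic form of 15 F4. Preparative chromatography on a chiral stationary phase then gives 15.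

Step 9. The nearly planar dienolate may be protonated with poor facial discrimination, because the C10 methyl and C1 flank C9 almost symmetrically. Protonation at C17 would give the conjugated isomer, and warming would lose thiolate to a ketene.
Fallback, from 13, back at 18: 13 is hydrated under the step 10 conditions through the C9-epimeric hydroperoxide F5 to the C9-epimeric hydroxy thioester F6. F6 is hydrogenated as in step 11 to the C9-epimeric trans-decalin F7. F7 is converted with LiN(SiMe3)2 (2.2 equiv, THF, −78 °C) into the dilithium alkoxide–enolate F8 and protonated with AcOH at −78 °C. In the chair decalin the axial methyls on C8 and C10 shield the same face of C9, so the proton should enter from the other face and give 18.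

Step 10. Oxygen capture at the C8 radical may show poor facial selectivity. Hydrogen-atom transfer may also reach the C5=C6 alkene, and the peroxyl radical may cyclise onto C6.
Fallback, from 15, back at 17: oxymercuration of 15 with Hg(OAc)2 in THF/H2O at rt gives the organomercurial F9, with water entering at the tertiary carbon from the less hindered side. Brief reductive demercuration with NaBH4 at 0 °C gives 17.

Further compounds
F1 | step 7 | S-ethyl buta-2,3-dienethioate | C=C=CC(=O)SCC
F2 | step 7 | racemic S-ethyl 6-bromo-5,5,8a-trimethyl-2-methylidene-1,2,3,5,6,7,8,8a-octahydronaphthalene-1-carbothioate, bromine cis to the C10 methyl, C9 epimers (6R,8aS shown) | CCSC(=O)C1[C@]2(C)CC[C@@H](Br)C(C)(C)C2=CCC1=C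
F3 | step 7 | racemic lithium dienolate corresponding to 14 | CCSC([O-])=C1[C@]2(C)CC[C@@H](Br)C(C)(C)C2=CCC1=C.[Li+]
F4 | step 7 | racemic form of 15 (1R,6R,8aS shown) | CCSC(=O)[C@H]1[C@]2(C)CC[C@@H](Br)C(C)(C)C2=CCC1=C
F5 | step 9 | S-ethyl (1R,2S,6R,8aS)-6-bromo-2-hydroperoxy-2,5,5,8a-tetramethyl-1,2,3,5,6,7,8,8a-octahydronaphthalene-1-carbothioate | CCSC(=O)[C@@H]1[C@]2(C)CC[C@@H](Br)C(C)(C)C2=CC[C@]1(C)OO
F6 | step 9 | S-ethyl (1R,2S,6R,8aS)-6-bromo-2-hydroxy-2,5,5,8a-tetramethyl-1,2,3,5,6,7,8,8a-octahydronaphthalene-1-carbothioate | CCSC(=O)[C@@H]1[C@]2(C)CC[C@@H](Br)C(C)(C)C2=CC[C@]1(C)O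
F7 | step 9 | S-ethyl (1R,2S,4aS,6R,8aR)-6-bromo-2-hydroxy-2,5,5,8a-tetramethyldecahydronaphthalene-1-carbothioate | CCSC(=O)[C@@H]1[C@]2(C)CC[C@@H](Br)C(C)(C)[C@H]2CC[C@]1(C)O
F8 | step 9 | dilithium alkoxide–enolate of F7 | CCSC([O-])=C1[C@]2(C)CC[C@@H](Br)C(C)(C)[C@H]2CC[C@]1(C)[O-].[Li+].[Li+]
F9 | step 10 | acetoxymercurio derivative of 17 (HgOAc on C17) | CCSC(=O)[C@H]1[C@]2(C)CC[C@@H](Br)C(C)(C)C2=CC[C@@]1(O)C[Hg]OC(C)=O
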